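Late in a run, free monomer heads for a floor, so that is where I start your quick number.

| flask | free monomer | pre-initiator | time |
|---|---|---|---|
| theta | 0.011 M | 0.51 mM | 6.0 h |
| delta | 0.011 M | 0.51 mM | 1.5 h |

    free monomer + initiator → living end + monomer in chains (k1 = 12 L mol⁻¹ min⁻¹)
    free monomer + living end → monomer in chains + living end, rate k2*[living end]*[free monomer] (k2 = 10 L mol⁻¹ min⁻¹)
    monomer in chains + living end → free monomer + living end, rate k3*[living end] as long as [monomer in chains] is above zero (k3 = 0.012 min⁻¹)
    pre-initiator → initiator (k4 = 0.0032 min⁻¹)

- which of the two ends with the longer chains by the average number of monomer units in a chain (chains begun, living or dead) ("neither" if they lie within 10 %) (theta / delta / neither)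
- average number of monomer units in a chain (chains begun, living or dead) at the end, theta
- average number of monomer units in a chain (chains begun, living or dead) at the end, delta

- the average divides the monomer in chains by the number of chains begun, living and dead together
- run time (theta): 6.0 h

A living end takes up free monomer in proportion to the free monomer present and gives monomer back at a steady rate. The two cancel at 1.20 mM, the monomer floor (the equilibrium monomer concentration): the free monomer at which a living end neither gains nor loses. No step removes a living end, so chains begun stay in the count, and the late length is

late length = (free monomer charged − floor) / pre-initiator charged = 19.2

Initiator lasts about 7.58 min against free monomer at its charge, much shorter than the 3.6 h half-life of pre-initiator. So I count pre-initiator turned over as chains begun, and let the excess of free monomer over the floor decay with the growth constant times the time-integral of those chains: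

theta: chains begun 0.349 mM, excess kept 47.4 %, length 14.8

delta: chains begun 0.128 mM, excess kept 94.2 %, length 4.49

I commit to theta. Your forecast also says theta, with 15.3 (range 14 to 16.5) for theta and 5.1 (4.6 to 5.6) for delta, holding that “Propagation is slow at these end concentrations and has not reached the monomer floor”. My lengths are shorter than yours, and delta's falls below your range.

The simulation gives theta, with 15.3 for theta and 5.12 for delta.

In theta at 6.00 h, monomer in chains is made 4.96 times faster than it is used up, a lower ratio than the 7.15 at 3.70 h. In theta at 6.00 h, free monomer over the floor is 4.83, with free monomer at 52.6 % of its charge and the floor at 10.9 %; this is the ratio to watch.

Theta's recipe with 0.0020 M of pre-initiator has 0.00127 M of living ends at 6.00 h, and the floor's allowance of 9.80 mM shared among them gives 7.70. That flask computes to an average length of 7.38, with free monomer at 14.6 % of its charge.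

(The constants belong to no real substance; what happens was integrated by code.)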